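## Retrosynthetic overview

1. Unit 1 is the flavanone whose ring B carries the ether oxygen at C4'. Unit 2 is the flavanone whose ring A carries it at C6. Usual flavanone locants apply in both. The last step removes four benzyl ethers.
2. Ring C of unit 2 is closed last, at O1–C8a. The carbinol oxygen of an open-chain (S)-β-silyloxy ketone is joined to a C–H carbon of ring A by oxidative dearomatisation, oxa-Michael addition and rearomatisation, so the C2–O bond is never touched and no 6-O/8-O isomer can form.
3. Enabling feature: in ring A of unit 2, C5–OH and C6–OAr form a 2-aryloxyphenol. In its orthoquinol acetate (C5=O, C6(OAc)(OAr)), C8a (para to C6) is the β-carbon of C4a=C8a, which is conjugated with both the C5 ring carbonyl and the C4 ketone and lies six atoms from the carbinol oxygen.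
4. Before that, the C2–aryl bond of unit 1 comes from rhodium-catalysed asymmetric 1,4-addition of the ring B boronate to 5,7-bis(benzyloxy)chromone. C2 of unit 2 comes from copper-catalysed asymmetric β-borylation/oxidation of a chalcone.
5. Ring A of unit 2 is bought with its three neighbouring oxygens (gallacetophenone), and the crowded diaryl ether is made early with a diaryliodonium salt. Ring order: pyranone of unit 1 (as chromone), then its C2 stereocentre, then ring C of unit 2.

Key step: step 10

Assumption: the absolute sense of induction in steps 4 and 9 is taken by analogy (chalcone for the copper–Josiphos catalyst, 2-cyclohexenone for the rhodium–bisphosphine catalyst); should either run the other way, the mirror-image ligand is used and nothing else changes.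

## Route

Step 1
Reactants: 1 2',3',4'-trihydroxyacetophenone (gallacetophenone)
Product: 2 1-[4-(benzyloxy)-2,3-dihydroxyphenyl]ethan-1-one
Conditions: BnBr (1.0 equiv), K2CO3 (1.0 equiv), DMF, N2, rt
Reagents that add atoms: benzyl bromide, BrCc1ccccc1
Why: Williamson ether synthesis under substrate control: the 4-OH, para to the acetyl group, is the most acidic phenol and the only one that is neither chelated to the ketone (2-OH) nor flanked on both sides (3-OH), so one equivalent of bromide should go there.

Step 2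
Reactants: 2 1-[4-(benzyloxy)-2,3-dihydroxyphenyl]ethan-1-one; 3 bis(4-bromophenyl)iodonium trifluoromethanesulfonate
Product: 4 1-[4-(benzyloxy)-3-(4-bromophenoxy)-2-hydroxyphenyl]ethan-1-one
Conditions: KOt-Bu (1.0 equiv), THF, 0 °C; then 3, 40 °C, N2
Reagents that add atoms: none
Why: Metal-free O-arylation of a phenoxide with a diaryliodonium salt (ligand coupling at trivalent iodine), a reaction type that accepts phenols with two ortho substituents; one equivalent of base forms the 3-phenoxide because the 2-OH stays locked in its hydrogen bond to the ketone, the order also seen in alkylations of such 2,3-dihydroxyaryl ketones.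

Step 3
Reactants: 4 1-[4-(benzyloxy)-3-(4-bromophenoxy)-2-hydroxyphenyl]ethan-1-one; 5 4-(benzyloxy)benzaldehyde
Product: 6 (E)-1-[4-(benzyloxy)-3-(4-bromophenoxy)-2-hydroxyphenyl]-3-[4-(benzyloxy)phenyl]prop-2-en-1-one
Conditions: KOH (50% aq), EtOH, rt; then cold 1 M HCl
Reagents that add atoms: none
Why: Claisen–Schmidt condensation of a 2-hydroxyacetophenone with a non-enolisable aldehyde, which in strong base stops at the (E)-chalcone phenoxide.

Step 4
Reactants: 6 (E)-chalcone
Product: 8 (S)-1-[4-(benzyloxy)-3-(4-bromophenoxy)-2-hydroxyphenyl]-3-[4-(benzyloxy)phenyl]-3-hydroxypropan-1-one, via benzylic pinacol boronate 7 (not isolated)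
Conditions: CuCl (5 mol%), NaOt-Bu (10 mol%), (R)-1-[(S)-2-(diphenylphosphino)ferrocenyl]ethyldicyclohexylphosphine (Josiphos, 5.5 mol%), B2pin2, MeOH, THF, rt; then NaBO3·4H2O, THF/H2O, 0 °C to rt
Reagents that add atoms: sodium perborate tetrahydrate, B(=O)O[O-].[Na+].O.O.O.O
Why: Copper-catalysed asymmetric conjugate borylation of a chalcone followed by stereoretentive oxidation of the C–B bond: the Josiphos-bound Cu–Bpin species adds to one face of the enone and so sets C2 of unit 2 as (S), and cold perborate should oxidise the benzylic boronate well before it attacks the chelated, hindered ketone.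

Step 5
Reactants: 8 (S)-β-hydroxy ketone
Product: 9 (S)-1-[4-(benzyloxy)-3-(4-bromophenoxy)-2-hydroxyphenyl]-3-[4-(benzyloxy)phenyl]-3-[(tert-butyldimethylsilyl)oxy]propan-1-one
Conditions: TBSCl, imidazole, DMF, rt
Reagents that add atoms: tert-butyldimethylsilyl chloride, CC(C)(C)[Si](C)(C)Cl
Why: Standard silylation of a secondary alcohol; the phenol that is hydrogen-bonded to the ketone is not silylated under these mild conditions (and a trace of aryl silyl ether would fall off on aqueous work-up).

Step 6
Reactants: 9 (S)-silyl ether aryl bromide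
Product: 10 (S)-1-{4-(benzyloxy)-2-hydroxy-3-[4-(4,4,5,5-tetramethyl-1,3,2-dioxaborolan-2-yl)phenoxy]phenyl}-3-[4-(benzyloxy)phenyl]-3-[(tert-butyldimethylsilyl)oxy]propan-1-one
Conditions: B2pin2, PdCl2(dppf) (3 mol%), KOAc, 1,4-dioxane, 85 °C
Reagents that add atoms: bis(pinacolato)diboron, CC1(C)OB(OC1(C)C)B1OC(C)(C)C(C)(C)O1
Why: Miyaura borylation of an aryl bromide, mild enough (acetate base) for the β-silyloxy ketone and the free chelated phenol.

Step 7
Reactants: 11 2',4',6'-trihydroxyacetophenone
Product: 12 1-[2,4-bis(benzyloxy)-6-hydroxyphenyl]ethan-1-one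
Conditions: BnBr (2.05 equiv), K2CO3, DMF, rt to 40 °C
Reagents that add atoms: benzyl bromide, BrCc1ccccc1
Why: Twofold Williamson etherification; one of the two equivalent ortho hydroxyls stays free because after the first ortho-alkylation the remaining one is chelated to the ketone.

Step 8
Reactants: 12 1-[2,4-bis(benzyloxy)-6-hydroxyphenyl]ethan-1-one
Product: 14 5,7-bis(benzyloxy)-4H-chromen-4-one, via enaminone 13 (not isolated)
Conditions: Me2NCH(OMe)2, toluene, 100 °C; then conc. HCl, CH2Cl2, 40 °C
Reagents that add atoms: N,N-dimethylformamide dimethyl acetal, COC(OC)N(C)C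
Why: Enaminone formation at the acetyl group and acid-induced addition–elimination of the ortho phenol (standard chromone synthesis).

Step 9
Reactants: 10 aryl pinacol boronate; 14 5,7-bis(benzyloxy)-4H-chromen-4-one
Product: 15 (2S)-5,7-bis(benzyloxy)-2-{4-[6-(benzyloxy)-3-{(3S)-3-[4-(benzyloxy)phenyl]-3-[(tert-butyldimethylsilyl)oxy]propanoyl}-2-hydroxyphenoxy]phenyl}chroman-4-one
Conditions: [Rh(OH)(cod)]2 (3 mol%), (S)-MeO-F12-BIPHEP [(S)-6,6'-dimethoxybiphenyl-2,2'-diylbis{bis(3,4,5-trifluorophenyl)phosphine}, 6.5 mol%], aq K3PO4, toluene, 40 °C, 14 in excess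
Reagents that add atoms: none
Why: Hayashi–Miyaura type rhodium-catalysed asymmetric 1,4-addition of an arylboron reagent to a chromone, a known entry to enantioenriched flavanones including 5,7-dioxygenated ones: the C2-symmetric bisphosphine blocks one face of the chromone in the aryl-rhodium insertion and so sets C2 of unit 1 as (S), and the two-phase, weakly basic medium leaves the new flavanone closed.

Step 10
Reactants: 15 unit 1 flavanone carrying the open-chain unit 2 (free C5 phenol, silylated carbinol)
Product: 19 (2S)-5,7-bis(benzyloxy)-2-(4-{[(2S)-7-(benzyloxy)-2-[4-(benzyloxy)phenyl]-5-hydroxy-4-oxochroman-6-yl]oxy}phenyl)chroman-4-one, via orthoquinol acetate 16 (not isolated), via desilylated orthoquinol acetate 17 (not isolated), via oxa-Michael adduct 18 (not isolated)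
Conditions: PhI(OAc)2 (1.0 equiv), CH2Cl2, −40 °C to 0 °C; then Bu4NF/AcOH (1:1), THF, −10 °C to rt
Reagents that add atoms: none
Why: Proposed new method: PhI(OAc)2 exchanges a ligand with the only free phenol (C5–OH of unit 2) and delivers acetate to the aryloxy-bearing ortho carbon C6 to give the 6-acetoxy-6-aryloxycyclohexa-2,4-dienone 16, buffered fluoride then frees the carbinol (17), whose oxygen adds to C8a, the β-carbon of the C4a=C8a double bond conjugated with both the C5 ring carbonyl and the C4 ketone (18), and loss of AcOH across C6/C8a restores the benzene ring. The closest known reaction type is the oxidative acetoxylation of 2-alkoxyphenols to orthoquinol acetates followed by fluoride-triggered attack of a tethered silyl-protected alcohol and rearomatisation to benzo-fused oxygen heterocycles; new here are the aryloxy/acetoxy ketal, the acyl-bearing acceptor and the one-pot format. The single ring closed is ring C of unit 2, by a 6-endo-trig oxa-Michael addition (C4a=C8a lies inside the forming ring). No lasting stereocentre is made: C6 and C8a are stereogenic only in 16–18 and become planar again, while C2 of unit 2 keeps its (S) configuration because its C–O bond is never broken and the medium is too weakly basic for retro-aldol, β-elimination or opening of the unit 1 flavanone. Site selectivity rests on the substrate: acetate goes to C6 because only there the developing cation is stabilised by an attached oxygen (C4a carries the acyl group, C8 only hydrogen), the carbinol oxygen can productively reach no electrophilic carbon other than C8a, and acetate rather than the aryloxide leaves from C6 because it is the weaker base and leaves an oxygen-stabilised cation. Adding fluoride only after the oxidant is spent keeps the more electron-rich product phenol 19 from being oxidised in turn.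

Step 11
Reactants: 19 tetra-O-benzyl biflavanone
Product: 20 (2S)-5,7-dihydroxy-2-(4-{[(2S)-5,7-dihydroxy-2-(4-hydroxyphenyl)-4-oxochroman-6-yl]oxy}phenyl)chroman-4-one (target)
Conditions: H2 (1 atm), 10% Pd/C, EtOAc/MeOH, rt
Reagents that add atoms: none
Why: Hydrogenolysis of aryl benzyl ethers under neutral conditions, the usual last step for flavanones, which touches neither the ketones, the diaryl ether nor the two base-sensitive stereocentres.

## Compound list

1 | 2',3',4'-trihydroxyacetophenone | CC(=O)c1ccc(O)c(O)c1O | starting material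
2 | 1-[4-(benzyloxy)-2,3-dihydroxyphenyl]ethan-1-one | CC(=O)c1ccc(OCc2ccccc2)c(O)c1O | intermediate
3 | bis(4-bromophenyl)iodonium trifluoromethanesulfonate | [O-]S(=O)(=O)C(F)(F)F.Brc1ccc([I+]c2ccc(Br)cc2)cc1 | starting material
4 | 1-[4-(benzyloxy)-3-(4-bromophenoxy)-2-hydroxyphenyl]ethan-1-one | CC(=O)c1ccc(OCc2ccccc2)c(Oc2ccc(Br)cc2)c1O | intermediate
5 | 4-(benzyloxy)benzaldehyde | O=Cc1ccc(OCc2ccccc2)cc1 | starting material
6 | (E)-chalcone of 4 and 5 | O=C(/C=C/c1ccc(OCc2ccccc2)cc1)c1ccc(OCc2ccccc2)c(Oc2ccc(Br)cc2)c1O | intermediate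
7 | (S)-β-(pinacolboryl) ketone (not isolated) | O=C(C[C@@H](c1ccc(OCc2ccccc2)cc1)B1OC(C)(C)C(C)(C)O1)c1ccc(OCc2ccccc2)c(Oc2ccc(Br)cc2)c1O | intermediate
8 | (S)-β-hydroxy ketone | O=C(C[C@@H](c1ccc(OCc2ccccc2)cc1)O)c1ccc(OCc2ccccc2)c(Oc2ccc(Br)cc2)c1O | intermediate
9 | (S)-β-(tert-butyldimethylsilyloxy) ketone, aryl bromide | O=C(C[C@@H](c1ccc(OCc2ccccc2)cc1)O[Si](C)(C)C(C)(C)C)c1ccc(OCc2ccccc2)c(Oc2ccc(Br)cc2)c1O | intermediate
10 | (S)-β-(tert-butyldimethylsilyloxy) ketone, aryl pinacol boronate | O=C(C[C@@H](c1ccc(OCc2ccccc2)cc1)O[Si](C)(C)C(C)(C)C)c1ccc(OCc2ccccc2)c(Oc2ccc(B3OC(C)(C)C(C)(C)O3)cc2)c1O | intermediate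
11 | 2',4',6'-trihydroxyacetophenone | CC(=O)c1c(O)cc(O)cc1O | starting material
12 | 1-[2,4-bis(benzyloxy)-6-hydroxyphenyl]ethan-1-one | CC(=O)c1c(O)cc(OCc2ccccc2)cc1OCc1ccccc1 | intermediate
13 | (E)-1-[2,4-bis(benzyloxy)-6-hydroxyphenyl]-3-(dimethylamino)prop-2-en-1-one (not isolated) | CN(C)/C=C/C(=O)c1c(O)cc(OCc2ccccc2)cc1OCc1ccccc1 | intermediate
14 | 5,7-bis(benzyloxy)-4H-chromen-4-one | O=c1ccoc2cc(OCc3ccccc3)cc(OCc3ccccc3)c12 | intermediate
15 | (2S)-flavanone unit 1 carrying the open-chain (S)-silyloxy ketone of unit 2 | O=C1C[C@@H](c2ccc(Oc3c(O)c(C(=O)C[C@@H](c4ccc(OCc5ccccc5)cc4)O[Si](C)(C)C(C)(C)C)ccc3OCc3ccccc3)cc2)Oc2cc(OCc3ccccc3)cc(OCc3ccccc3)c21 | intermediate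
16 | orthoquinol acetate, silyl ether (C6 epimers, not isolated) | O=C1C[C@@H](c2ccc(OC3(OC(C)=O)C(=O)C(C(=O)C[C@@H](c4ccc(OCc5ccccc5)cc4)O[Si](C)(C)C(C)(C)C)=CC=C3OCc3ccccc3)cc2)Oc2cc(OCc3ccccc3)cc(OCc3ccccc3)c21 | intermediate
17 | orthoquinol acetate, free carbinol (not isolated) | O=C1C[C@@H](c2ccc(OC3(OC(C)=O)C(=O)C(C(=O)C[C@@H](c4ccc(OCc5ccccc5)cc4)O)=CC=C3OCc3ccccc3)cc2)Oc2cc(OCc3ccccc3)cc(OCc3ccccc3)c21 | intermediate
18 | oxa-Michael adduct, enol form (C6 and C8a epimers, not isolated) | O=C1C[C@@H](c2ccc(OC3(OC(C)=O)C(O)=C4C(=O)C[C@@H](c5ccc(OCc6ccccc6)cc5)OC4C=C3OCc3ccccc3)cc2)Oc2cc(OCc3ccccc3)cc(OCc3ccccc3)c21 | intermediate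
19 | (2S,2''S)-tetra-O-benzyl biflavanone with free 5-OH in unit 2 | O=C1C[C@@H](c2ccc(Oc3c(OCc4ccccc4)cc4c(c3O)C(=O)C[C@@H](c3ccc(OCc5ccccc5)cc3)O4)cc2)Oc2cc(OCc3ccccc3)cc(OCc3ccccc3)c21 | intermediate
20 | (2S,2''S)-biflavanone CNP0184214.1 | O=C1C[C@@H](c2ccc(Oc3c(O)cc4c(c3O)C(=O)C[C@@H](c3ccc(O)cc3)O4)cc2)Oc2cc(O)cc(O)c21 | target

## Step count and risks

Total steps: 11. Longest linear sequence: 9 (steps 1–6, 9, 10, 11).

**1. Step 10 (new method).**
- What may go wrong: acetate may be delivered to the unsubstituted para carbon C8 instead of C6. The mixed ketal may also collapse hydrolytically to the orthoquinone, losing the unit 1 aryloxide before the carbinol adds.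
- Fallback with known chemistry, from 15 back to 19: Teuber oxidation of 15 with (KSO3)2NO (acetone/aq KH2PO4) uses that same free para position and should give the 2-acyl-1,4-benzoquinone F1.
- Bu4NF/AcOH then frees the carbinol. It adds to C8a, the 3-position of an acylquinone and its known site of nucleophilic attack, and tautomerises (Na2S2O4 wash) to the 5,8-dihydroxyflavanone F2.
- The unchelated 8-OH is sulfonylated selectively (Tf2O, 2,6-lutidine, CH2Cl2, −78 °C) to the 8-triflate F3.
- Reduction of the aryl triflate with Pd(OAc)2, dppf, HCO2H and Et3N returns 19.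

**2. Step 9.**
- What may go wrong: transmetalation of the bulky pinacol boronate may be slow and protodeboronation may compete. Facial selectivity on the electron-rich, 5-substituted chromone may be poor.
- Fallback, from 9 and 12 back to 15, building ring C of unit 1 from an aldehyde instead: formylation of 9 (Pd(OAc)2, di(1-adamantyl)-n-butylphosphine, CO/H2, TMEDA, toluene, 100 °C) gives the aldehyde F4.
- Compound 12 with TMSOTf/Et3N gives the bis(trimethylsilyl) enol ether F5.
- A catalytic asymmetric Mukaiyama aldol reaction of F4 with F5 follows. It uses the N-tosyltryptophan-derived B-butyloxazaborolidinone enantiomer that gives the (R)-carbinol (EtCN, −78 °C, mild acidic work-up) and gives the (R)-aldol F6.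
- Mitsunobu cyclisation (PPh3, DIAD, toluene, 0 °C) through the ortho phenol of ring A of unit 1 closes the ring with inversion to the (S)-flavanone 15.

**3. Step 2.**
- What may go wrong: the wrong oxygen may be arylated, or the iodonium salt may oxidise the catechol-type phenoxide.
- Fallback, from 2 back to 4: nucleophilic aromatic substitution on 1-fluoro-4-nitrobenzene (K2CO3, DMF, 60 °C) gives the nitrophenyl ether F7.
- Any 2-O-aryl isomer should equilibrate to F7 by Smiles rearrangement, because the ketone-conjugated 2-phenoxide is the more stable anion.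
- Fe/NH4Cl (EtOH/H2O) gives the aniline F8, and Sandmeyer bromination (t-BuONO, CuBr2, MeCN) returns 4.

## Further compounds

F1 | step 10 | 2-acyl-1,4-benzoquinone from 15 (C5 and C8 carbonyls, silyl ether kept) | O=C1C[C@@H](c2ccc(OC3=C(OCc4ccccc4)C(=O)C=C(C(=O)C[C@@H](c4ccc(OCc5ccccc5)cc4)O[Si](C)(C)C(C)(C)C)C3=O)cc2)Oc2cc(OCc3ccccc3)cc(OCc3ccccc3)c21
F2 | step 10 | 8-hydroxy analogue of 19 (5,8-dihydroxyflavanone in unit 2) | O=C1C[C@@H](c2ccc(Oc3c(OCc4ccccc4)c(O)c4c(c3O)C(=O)C[C@@H](c3ccc(OCc5ccccc5)cc3)O4)cc2)Oc2cc(OCc3ccccc3)cc(OCc3ccccc3)c21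
F3 | step 10 | 8-trifluoromethanesulfonate of F2 | O=C1C[C@@H](c2ccc(Oc3c(OCc4ccccc4)c(OS(=O)(=O)C(F)(F)F)c4c(c3O)C(=O)C[C@@H](c3ccc(OCc5ccccc5)cc3)O4)cc2)Oc2cc(OCc3ccccc3)cc(OCc3ccccc3)c21
F4 | step 9 | 4-aryloxybenzaldehyde from 9 | O=Cc1ccc(Oc2c(O)c(C(=O)C[C@@H](c3ccc(OCc4ccccc4)cc3)O[Si](C)(C)C(C)(C)C)ccc2OCc2ccccc2)cc1
F5 | step 9 | bis(trimethylsilyl) enol ether of 12 | C=C(O[Si](C)(C)C)c1c(O[Si](C)(C)C)cc(OCc2ccccc2)cc1OCc1ccccc1
F6 | step 9 | (R)-aldol of F4 and F5 (open-chain unit 1) | O=C(C[C@H](c1ccc(Oc2c(O)c(C(=O)C[C@@H](c3ccc(OCc4ccccc4)cc3)O[Si](C)(C)C(C)(C)C)ccc2OCc2ccccc2)cc1)O)c1c(O)cc(OCc2ccccc2)cc1OCc1ccccc1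
F7 | step 2 | 1-[4-(benzyloxy)-2-hydroxy-3-(4-nitrophenoxy)phenyl]ethan-1-one | CC(=O)c1ccc(OCc2ccccc2)c(Oc2ccc([N+](=O)[O-])cc2)c1O
F8 | step 2 | 1-[3-(4-aminophenoxy)-4-(benzyloxy)-2-hydroxyphenyl]ethan-1-one | CC(=O)c1ccc(OCc2ccccc2)c(Oc2ccc(N)cc2)c1O
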